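I decided to reckon the small thing in Tuesday's flask, its Q, and to take J as a scaled reading from the alpha run.

| flask | D | G | E | remark | time |
|---|---|---|---|---|---|
| alpha | 20 mM | 2 equiv | 4 equiv | run made earlier |  |
| zeta | 20 mM | 2 equiv | 5.6 equiv | run made earlier |  |
| theta | 20 mM | 2 equiv | 8.8 equiv | run made earlier |  |
| Tuesday's | 20 mM | 2.00 equiv | 4.00 equiv (fed, over 5.0 h) | all else is in the flask from the start; the feed brings no volume worth counting | 12 h |
| Wednesday's | 20 mM (fed, over 5.0 h) | 2.00 equiv | 4.00 equiv | all else is in the flask from the start; the feed brings no volume worth counting | 12 h |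
| Sunday's | 20 mM | 2.00 equiv | 4.00 equiv | everything together at the start | 12 h |

| run | time / h | J / % | Q / % |
|---|---|---|---|
| alpha | 1.00 | 4.8 | 26.5 |
| alpha | 2.00 | 10.3 | 27.3 |
| alpha | 5.00 | 21.3 | 27.5 |
| alpha | 12.0 | 32.6 | 27.3 |
| zeta | 1.00 | 5.9 | 34.0 |
| zeta | 2.00 | 12.6 | 34.6 |
| zeta | 5.00 | 24.6 | 34.3 |
| zeta | 12.0 | 30.6 | 33.8 |
| theta | 1.50 | 11.5 | 45.1 |
| theta | 4.00 | 23.1 | 44.5 |
| theta | 8.00 | 24.8 | 44.1 |
| theta | 12.0 | 20.7 | 44.4 |

(readings scatter by 0.5 percentage points)

- J is meant together with its X
- solid, in amounts per volume of the solution: X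
- steps under discussion: D + E -> Q; D + G -> Z; E + J -> L; E + Z -> J; X <-> J

- the flask with the highest share of J in J plus Q ("all alike" if they lie within 1.5 percentage points) (Tuesday's / Wednesday's / Sunday's / all alike)
- share of J in J plus Q at the end, Tuesday's
- share of J in J plus Q at the end, Wednesday's
- share of J in J plus Q at the end, Sunday's

I went up the time scales from the fastest. In alpha, Q read 26.5% after 1.00 h and 27.5% after 5.00 h. That gave a rough reading of D's mean life:

mean life = 0.302 h

Next came the feed of 5.0 h, far longer. I named the fraction of the E feed delivered within one mean life of D the overlap: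

overlap = mean life / feed time = 0.0603

Above that stood J, which in alpha was still rising, from 21.3% after 5.00 h to 32.6% after 12.0 h.

The selectivity factor came from alpha's final Q, with E and G both falling:

s = ln(E start / E end) / ln(G start / G end) = 0.156

For Tuesday's flask, I took G between its charge and half of it:

Q = s × overlap × E charged / G = 1.89% to 3.78%

Scaling alpha's J by the larger stock of Z that I reckoned for Tuesday's flask, with no allowance for late E, put Tuesday's share between 92.0% and 95.9%. Sunday's flask has alpha's recipe, so I took alpha's final readings, which give 54.4%.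

The forecast named Tuesday's, with 89%, 52% and 54.4% for Tuesday's, Wednesday's and Sunday's, reasoning that “E is scarce while D is consumed”. Its Tuesday figure lay below my range.

The flasks gave 92.9%, 52.3% and 54.0% in that order, so Tuesday's led.

    D + E → Q (k = 0.00430 M⁻¹ s⁻¹)
    D + G → Z (k = 0.0270 M⁻¹ s⁻¹)
    E + J → L (k = 2.00 × 10⁻⁴ M⁻¹ s⁻¹)
    E + Z → J (k = 3.30 × 10⁻⁴ M⁻¹ s⁻¹)
    X ⇌ J, rate k5*(cs5 - [J]) while solid is left; crystals form when [J] > cs5 (solubility = 7.40 mM, k = 0.0120 s⁻¹)

D's half-life by the step to Z alone, concentrations as charged, was 0.18 h on Sunday's, shorter than the feed of Tuesday's flask. Tuesday's Q stood at 3.17% after 12.0 h, inside the range of 1.89% to 3.78% that the overlap of 0.0603 had given. With equivalents and feed time held, the mean life goes inversely with D's concentration, so the flask like Tuesday's but with 34 mM of D has an overlap of 0.0355 and Q of 1.11% to 2.22%. Computed, it holds 1.97% of Q and a share of 96.6%.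

All runs are simulated for an exercise, noise included.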